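The whole route depends on cutting the O1–C5 bond of the oxolane ring. C5 bears only a methyl group, lies trans to the dienyl-bearing C2 and cis to the C3 hydroxyl. C5 and its methyl can therefore be read as a former terminal vinyl group. One aerobic cobalt-catalysed cyclisation closes the ring, sets C5 under control of C2 and C3, and finishes the exocyclic carbon as CH3. Its precursor is an erythro hex-5-ene-1,2,3-triol with the C2 hydroxyl free, the C3 oxygen benzoylated and the C1 oxygen carried as a TBS ether. TBS is chosen because it can later be cleaved beside a secondary TBS ether. Two olefinations then join the oxolane to the chlorinated isochromenone.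

Key step: step 6

Assumption: the open-chain carbons C1–C6 keep their numbers in the oxolane (C6 becomes the methyl group, C1 the exocyclic carbon). The cobalt complex, the formyl ylide and the chloro Weinreb amide are bought.

Step 1
Reactants: 1 propargyl alcohol; 2 allyl bromide
Product: 3 hex-5-en-2-yn-1-ol
Conditions: CuI (10 mol%), K2CO3, Bu4NI (cat.), DMF, rt
Reagents that add atoms: none
Why: Copper-acetylide allylation of a terminal alkyne with an allylic halide should give the skipped enyne, and carbonate is too weak a base to cause O-allylation.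

Step 2
Reactants: 3 hex-5-en-2-yn-1-ol
Product: 4 (2E)-hexa-2,5-dien-1-ol
Conditions: LiAlH4, THF, 0 °C to reflux; aqueous work-up
Reagents that add atoms: none
Why: Alkoxide-directed trans-hydroalumination of a propargylic alcohol should give only the E-allylic alcohol, and the isolated terminal alkene is inert to LiAlH4.

Step 3
Reactants: 4 (2E)-hexa-2,5-dien-1-ol
Product: 5 [(2S,3S)-3-(prop-2-en-1-yl)oxiran-2-yl]methanol
Conditions: Ti(OiPr)4 (5–10 mol%), L-(+)-diisopropyl tartrate (cat.), t-BuOOH, 4 Å molecular sieves, CH2Cl2, −20 °C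
Reagents that add atoms: tert-butyl hydroperoxide, CC(C)(C)OO
Why: In the Sharpless asymmetric epoxidation the L-(+)-tartrate complex delivers oxygen to the face of the E-allylic alcohol that gives the (2S,3S)-epoxide, and only the titanium-bound allylic alkene reacts, so the terminal alkene is left alone.

Step 4
Reactants: 5 [(2S,3S)-3-(prop-2-en-1-yl)oxiran-2-yl]methanol; 6 benzoic acid
Product: 7 (2S,3R)-1,2-dihydroxyhex-5-en-3-yl benzoate
Conditions: Ti(OiPr)4 (1.5 equiv), CH2Cl2, rt; dilute acid work-up
Reagents that add atoms: none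
Why: In this titanium-assisted opening of a 2,3-epoxy alcohol, chelation of the epoxy alkoxide steers benzoate to the distal carbon C3 in an SN2 process, so C3 is inverted to R, C2 stays S, and the erythro array results.

Step 5
Reactants: 7 (2S,3R)-1,2-dihydroxyhex-5-en-3-yl benzoate
Product: 8 (2S,3R)-1-{[tert-butyl(dimethyl)silyl]oxy}-2-hydroxyhex-5-en-3-yl benzoate
Conditions: TBSCl (1.05 equiv), imidazole, CH2Cl2, 0 °C
Reagents that add atoms: tert-butyldimethylsilyl chloride, CC(C)(C)[Si](C)(C)Cl
Why: Sterically controlled silylation should take the primary hydroxyl of the 1,2-diol only, and the low temperature and short contact with base are meant to suppress benzoyl migration.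

Step 6
Reactants: 8 (2S,3R)-1-{[tert-butyl(dimethyl)silyl]oxy}-2-hydroxyhex-5-en-3-yl benzoate
Product: 9 (2S,3R,5S)-2-({[tert-butyl(dimethyl)silyl]oxy}methyl)-5-methyloxolan-3-yl benzoate
Conditions: Co(modp)2 (10 mol%; bis(1-morpholinocarbamoyl-4,4-dimethylpentane-1,3-dionato)cobalt), O2 (1 atm), cyclohexa-1,4-diene (large excess), toluene, 60 °C
Reagents that add atoms: none
Why: This is the known aerobic cobalt-catalysed oxidative cyclisation of pent-4-en-1-ols run with reductive termination: the divalent cobalt diketonate binds O2 and the C2 hydroxyl of 8, the trivalent cobalt species so formed oxidises the coordinated C5=C6 alkene while the hydroxyl oxygen attacks C5, and the primary C6 radical that leaves the metal takes a hydrogen atom from cyclohexa-1,4-diene, which ends as benzene while O2 ends as water. The oxolane ring closes in the 5-exo-trig mode through the new O1–C5 bond, the 6-endo alternative being disfavoured for a monosubstituted alkene. C5 is the only new stereocentre and is set by the substrate: in the chair-like transition state the CH2OTBS group on C2 and the benzoyloxy group on C3 can both lie pseudo-equatorial, which puts the nascent methyl trans to the C2 substituent and cis to the C3 oxygen, that is 5S. The diastereoselectivity needed is secured because C2 and C3 are trans, so the two empirical preferences of this reaction (trans to the carbinol substituent, cis to the substituent one carbon further on) select the same alkene face. Chemoselectivity is secured by masking the C1 and C3 oxygens, which leaves a single hydroxyl able to reach the alkene, and by the excess of diene, which should let hydrogen transfer outrun capture of the radical by O2.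

Step 7
Reactants: 9 (2S,3R,5S)-2-({[tert-butyl(dimethyl)silyl]oxy}methyl)-5-methyloxolan-3-yl benzoate
Product: 10 (2S,3R,5S)-2-({[tert-butyl(dimethyl)silyl]oxy}methyl)-5-methyloxolan-3-ol
Conditions: K2CO3 (cat.), MeOH, rt
Reagents that add atoms: none
Why: Base-catalysed transesterification removes the benzoate at a stage where no base-sensitive group is present, and the primary TBS ether and all stereocentres are unaffected.

Step 8
Reactants: 10 (2S,3R,5S)-2-({[tert-butyl(dimethyl)silyl]oxy}methyl)-5-methyloxolan-3-ol
Product: 11 tert-butyl{[(2S,3R,5S)-3-{[tert-butyl(dimethyl)silyl]oxy}-5-methyloxolan-2-yl]methoxy}dimethylsilane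
Conditions: TBSOTf, 2,6-lutidine, CH2Cl2, 0 °C
Reagents that add atoms: tert-butyldimethylsilyl triflate, CC(C)(C)[Si](C)(C)OS(=O)(=O)C(F)(F)F
Why: Silyl triflate silylation covers the ring-bound secondary alcohol with a group that can leave in the final fluoride step together with the phenol silyl ethers.

Step 9
Reactants: 11 tert-butyl{[(2S,3R,5S)-3-{[tert-butyl(dimethyl)silyl]oxy}-5-methyloxolan-2-yl]methoxy}dimethylsilane
Product: 12 [(2S,3R,5S)-3-{[tert-butyl(dimethyl)silyl]oxy}-5-methyloxolan-2-yl]methanol
Conditions: TFA–H2O–THF (1:1:4), 0 °C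
Reagents that add atoms: none
Why: Acid hydrolysis of silyl ethers is governed by steric access, so the primary TBS ether should go well before the secondary one, as is routine for 3,5-bis-silylated 2-deoxypentofuranose systems of the same skeleton.

Step 10
Reactants: 12 [(2S,3R,5S)-3-{[tert-butyl(dimethyl)silyl]oxy}-5-methyloxolan-2-yl]methanol; 13 (triphenylphosphoranylidene)acetaldehyde
Product: 15 (2E)-3-[(2S,3R,5S)-3-{[tert-butyl(dimethyl)silyl]oxy}-5-methyloxolan-2-yl]prop-2-enal, via oxolane-2-carbaldehyde 14 (not isolated)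
Conditions: Dess–Martin periodinane (1.1 equiv), CH2Cl2, 0 °C to rt; then 13 (1.3 equiv), rt to 40 °C
Reagents that add atoms: none
Why: Dess–Martin oxidation gives the sensitive α-alkoxy-β-silyloxy aldehyde without base, and it is consumed in the same flask by a Wittig reaction with the stabilised formyl ylide, which should give the E-enal without touching C2.

Step 11
Reactants: 16 methyl orsellinate (methyl 2,4-dihydroxy-6-methylbenzoate)
Product: 17 methyl 3-chloro-4,6-dihydroxy-2-methylbenzoate
Conditions: SO2Cl2 (1.0 equiv), Et2O, 0 °C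
Reagents that add atoms: sulfuryl chloride, O=S(=O)(Cl)Cl
Why: Electrophilic aromatic chlorination of 6-alkylresorcylates goes first to the position next to the alkyl group (ortho to the free hydroxyl, para to the chelated one), and one equivalent of reagent limits dichlorination.

Step 12
Reactants: 17 methyl 3-chloro-4,6-dihydroxy-2-methylbenzoate
Product: 18 methyl 3-chloro-4,6-bis(methoxymethoxy)-2-methylbenzoate
Conditions: NaH, MOMCl, DMF, 0 °C to rt
Reagents that add atoms: chloromethyl methyl ether, COCCl
Why: Williamson-type alkylation of both phenoxides installs acetals that tolerate the amide base of the next step and fall off under the acid used for ring closure.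

Step 13
Reactants: 18 methyl 3-chloro-4,6-bis(methoxymethoxy)-2-methylbenzoate; 19 2-chloro-N-methoxy-N-methylacetamide
Product: 20 methyl 3-chloro-2-(3-chloro-2-oxopropyl)-4,6-bis(methoxymethoxy)benzoate
Conditions: LiN(iPr)2 (1.1 equiv), THF, −78 °C; then 19, −78 °C; AcOH quench at −78 °C
Reagents that add atoms: none
Why: Lateral lithiation of the ortho-toluate is followed by a Weinreb ketone synthesis, and the chelated tetrahedral adduct lasts until the cold acidic quench, so over-addition and enolisation of the chloro ketone are avoided.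

Step 14
Reactants: 20 methyl 3-chloro-2-(3-chloro-2-oxopropyl)-4,6-bis(methoxymethoxy)benzoate
Product: 22 5-chloro-3-(chloromethyl)-6,8-dihydroxy-1H-isochromen-1-one, via dihydroxy keto ester 21 (not isolated)
Conditions: conc. HCl (cat.), MeOH, 50 °C; solvent switch; p-TsOH·H2O (cat.), toluene, reflux
Reagents that add atoms: none
Why: Acidic acetal exchange frees the phenols, and acid-catalysed enol lactonisation of the benzyl ketone onto the neighbouring ester then closes the six-membered pyranone with loss of methanol, acid being chosen because the chloro ketone would not tolerate enolate conditions.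

Step 15
Reactants: 22 5-chloro-3-(chloromethyl)-6,8-dihydroxy-1H-isochromen-1-one
Product: 23 6,8-bis{[tert-butyl(dimethyl)silyl]oxy}-5-chloro-3-(chloromethyl)-1H-isochromen-1-one
Conditions: TBSOTf (2.5 equiv), 2,6-lutidine, CH2Cl2, 0 °C to rt
Reagents that add atoms: tert-butyldimethylsilyl triflate, CC(C)(C)[Si](C)(C)OS(=O)(=O)C(F)(F)F
Why: The silyl triflate is reactive enough for the hydrogen-bonded C8 phenol, and the hindered pyridine base cannot displace the allylic chloride.

Step 16
Reactants: 23 6,8-bis{[tert-butyl(dimethyl)silyl]oxy}-5-chloro-3-(chloromethyl)-1H-isochromen-1-one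
Product: 24 diethyl [(6,8-bis{[tert-butyl(dimethyl)silyl]oxy}-5-chloro-1-oxo-1H-isochromen-3-yl)methyl]phosphonate
Conditions: P(OEt)3 (neat), Bu4NI (cat.), 130 °C
Reagents that add atoms: triethyl phosphite, CCOP(OCC)OCC
Why: The Michaelis–Arbuzov reaction of an allylic-type primary chloride proceeds under neutral conditions that leave the aryl silyl ethers, the aryl chloride and the lactone untouched.

Step 17
Reactants: 24 diethyl [(6,8-bis{[tert-butyl(dimethyl)silyl]oxy}-5-chloro-1-oxo-1H-isochromen-3-yl)methyl]phosphonate; 15 (2E)-3-[(2S,3R,5S)-3-{[tert-butyl(dimethyl)silyl]oxy}-5-methyloxolan-2-yl]prop-2-enal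
Product: 25 6,8-bis{[tert-butyl(dimethyl)silyl]oxy}-3-{(1E,3E)-4-[(2S,3R,5S)-3-{[tert-butyl(dimethyl)silyl]oxy}-5-methyloxolan-2-yl]buta-1,3-dien-1-yl}-5-chloro-1H-isochromen-1-one
Conditions: 24 (1.2 equiv), LiN(SiMe3)2 (1.15 equiv), THF, −78 °C; then 15, −78 to 0 °C
Reagents that add atoms: none
Why: In this Horner–Wadsworth–Emmons olefination the carbanion is delocalised through C3=C4 and the benzo ring into the lactone carbonyl, so it behaves as a stabilised phosphonate anion that adds reversibly to the enal and should give the new alkene E.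

Step 18
Reactants: 25 the tris-TBS ether from step 17
Product: 26 5-chloro-6,8-dihydroxy-3-{(1E,3E)-4-[(2S,3R,5S)-3-hydroxy-5-methyloxolan-2-yl]buta-1,3-dien-1-yl}-1H-isochromen-1-one (target)
Conditions: HF·pyridine, pyridine, THF, 0 °C to rt
Reagents that add atoms: none
Why: Fluoride-driven Si–O cleavage under pyridine buffering removes all three silyl groups without opening the lactone, ionising the allylic C2–O1 bond or isomerising the diene.

Compound list
1 | propargyl alcohol | C#CCO | starting material
2 | allyl bromide | C=CCBr | starting material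
3 | hex-5-en-2-yn-1-ol | C=CCC#CCO | intermediate
4 | (2E)-hexa-2,5-dien-1-ol | C=CC/C=C/CO | intermediate
5 | [(2S,3S)-3-(prop-2-en-1-yl)oxiran-2-yl]methanol | C=CC[C@@H]1O[C@H]1CO | intermediate
6 | benzoic acid | OC(=O)c1ccccc1 | starting material
7 | (2S,3R)-1,2-dihydroxyhex-5-en-3-yl benzoate | C=CC[C@@H](OC(=O)c1ccccc1)[C@@H](O)CO | intermediate
8 | (2S,3R)-1-{[tert-butyl(dimethyl)silyl]oxy}-2-hydroxyhex-5-en-3-yl benzoate | C=CC[C@@H](OC(=O)c1ccccc1)[C@@H](O)CO[Si](C)(C)C(C)(C)C | intermediate
9 | (2S,3R,5S)-2-({[tert-butyl(dimethyl)silyl]oxy}methyl)-5-methyloxolan-3-yl benzoate | C[C@H]1C[C@@H](OC(=O)c2ccccc2)[C@H](CO[Si](C)(C)C(C)(C)C)O1 | intermediate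
10 | (2S,3R,5S)-2-({[tert-butyl(dimethyl)silyl]oxy}methyl)-5-methyloxolan-3-ol | C[C@H]1C[C@@H](O)[C@H](CO[Si](C)(C)C(C)(C)C)O1 | intermediate
11 | tert-butyl{[(2S,3R,5S)-3-{[tert-butyl(dimethyl)silyl]oxy}-5-methyloxolan-2-yl]methoxy}dimethylsilane | C[C@H]1C[C@@H](O[Si](C)(C)C(C)(C)C)[C@H](CO[Si](C)(C)C(C)(C)C)O1 | intermediate
12 | [(2S,3R,5S)-3-{[tert-butyl(dimethyl)silyl]oxy}-5-methyloxolan-2-yl]methanol | C[C@H]1C[C@@H](O[Si](C)(C)C(C)(C)C)[C@H](CO)O1 | intermediate
13 | (triphenylphosphoranylidene)acetaldehyde | O=CC=P(c1ccccc1)(c1ccccc1)c1ccccc1 | starting material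
14 | (2R,3R,5S)-3-{[tert-butyl(dimethyl)silyl]oxy}-5-methyloxolane-2-carbaldehyde | C[C@H]1C[C@@H](O[Si](C)(C)C(C)(C)C)[C@H](C=O)O1 | intermediate
15 | (2E)-3-[(2S,3R,5S)-3-{[tert-butyl(dimethyl)silyl]oxy}-5-methyloxolan-2-yl]prop-2-enal | C[C@H]1C[C@@H](O[Si](C)(C)C(C)(C)C)[C@H](/C=C/C=O)O1 | intermediate
16 | methyl orsellinate | COC(=O)c1c(C)cc(O)cc1O | starting material
17 | methyl 3-chloro-4,6-dihydroxy-2-methylbenzoate | COC(=O)c1c(C)c(Cl)c(O)cc1O | intermediate
18 | methyl 3-chloro-4,6-bis(methoxymethoxy)-2-methylbenzoate | COC(=O)c1c(C)c(Cl)c(OCOC)cc1OCOC | intermediate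
19 | 2-chloro-N-methoxy-N-methylacetamide | CON(C)C(=O)CCl | starting material
20 | methyl 3-chloro-2-(3-chloro-2-oxopropyl)-4,6-bis(methoxymethoxy)benzoate | COC(=O)c1c(CC(=O)CCl)c(Cl)c(OCOC)cc1OCOC | intermediate
21 | methyl 3-chloro-2-(3-chloro-2-oxopropyl)-4,6-dihydroxybenzoate | COC(=O)c1c(CC(=O)CCl)c(Cl)c(O)cc1O | intermediate
22 | 5-chloro-3-(chloromethyl)-6,8-dihydroxy-1H-isochromen-1-one | O=c1oc(CCl)cc2c(Cl)c(O)cc(O)c12 | intermediate
23 | 6,8-bis{[tert-butyl(dimethyl)silyl]oxy}-5-chloro-3-(chloromethyl)-1H-isochromen-1-one | O=c1oc(CCl)cc2c(Cl)c(O[Si](C)(C)C(C)(C)C)cc(O[Si](C)(C)C(C)(C)C)c12 | intermediate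
24 | diethyl [(6,8-bis{[tert-butyl(dimethyl)silyl]oxy}-5-chloro-1-oxo-1H-isochromen-3-yl)methyl]phosphonate | CCOP(=O)(OCC)Cc1cc2c(Cl)c(O[Si](C)(C)C(C)(C)C)cc(O[Si](C)(C)C(C)(C)C)c2c(=O)o1 | intermediate
25 | tris-TBS ether of the target, (1E,3E), (2S,3R,5S) | C[C@H]1C[C@@H](O[Si](C)(C)C(C)(C)C)[C@H](/C=C/C=C/c2cc3c(Cl)c(O[Si](C)(C)C(C)(C)C)cc(O[Si](C)(C)C(C)(C)C)c3c(=O)o2)O1 | intermediate
26 | 5-chloro-6,8-dihydroxy-3-{(1E,3E)-4-[(2S,3R,5S)-3-hydroxy-5-methyloxolan-2-yl]buta-1,3-dien-1-yl}-1H-isochromen-1-one | C[C@H]1C[C@@H](O)[C@H](/C=C/C=C/c2cc3c(Cl)c(O)cc(O)c3c(=O)o2)O1 | target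

Total step count: 18. Longest linear sequence: 12 steps (steps 1–10, 17, 18). Steps 11–16 form the convergent branch.

Steps most likely to fail

Step 6. The cyclised primary radical may be captured by O2 faster than it receives hydrogen, the hydrogen donor may drain the active catalyst, or benzoyl migration from the C3 to the C2 oxygen at 60 °C may remove the nucleophile. The fallback sets out from 8 and accepts oxygen capture on purpose. The established oxygenative variant (Co(modp)2, O2, t-BuOOH (cat.), iPrOH, 55 °C) should give the trans-configured 5-(hydroxymethyl)oxolane F1. Iodination (I2, PPh3, imidazole, CH2Cl2) would then give the 5-(iodomethyl)oxolane F2. Radical reduction (Bu3SnH, AIBN, toluene, 80 °C) would turn CH2I into CH3 and return to the route at 9.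

Step 13. Proton transfer from the chloromethyl group of the amide, or SN2 displacement at it, may compete with acyl addition of the soft benzylic anion. The fallback sets out from 18 and uses a two-carbon unit without a leaving group. The lithiated toluate would be acylated with 2-{[tert-butyl(dimethyl)silyl]oxy}-N-methoxy-N-methylacetamide to give the silyloxy ketone F3. The acid treatment of step 14 would strip the silyl and MOM groups and close the lactone to the 3-(hydroxymethyl)isochromenone F4. An Appel chlorination (PPh3, CCl4, THF), which spares phenols, would convert the primary allylic alcohol into the chloride and rejoin the route at 22.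

Step 17. The strongly basic medium may cause γ-deprotonation of the enal with loss of the C3 silyloxy group, attack on the lactone or the aryl silyl ethers, or incomplete E-selectivity. The fallback sets out from 23 and 15 and separates bond formation from control of geometry. Heating 23 with PPh3 in toluene would give the isochromenonylmethyl phosphonium chloride F5. Its stabilised ylide forms with K2CO3 and 18-crown-6 in CH2Cl2 at rt. A Wittig reaction with 15 would give 25 together with its (1Z,3E)-isomer F6. Equilibration of the mixture with I2 (cat.) in CH2Cl2 under daylight should funnel the material to the all-E diene and come back at 25.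

Further compounds
F1 | step 6 | (2S,3R,5R)-2-({[tert-butyl(dimethyl)silyl]oxy}methyl)-5-(hydroxymethyl)oxolan-3-yl benzoate | OC[C@H]1C[C@@H](OC(=O)c2ccccc2)[C@H](CO[Si](C)(C)C(C)(C)C)O1
F2 | step 6 | (2S,3R,5R)-2-({[tert-butyl(dimethyl)silyl]oxy}methyl)-5-(iodomethyl)oxolan-3-yl benzoate | IC[C@H]1C[C@@H](OC(=O)c2ccccc2)[C@H](CO[Si](C)(C)C(C)(C)C)O1
F3 | step 13 | methyl 2-(3-{[tert-butyl(dimethyl)silyl]oxy}-2-oxopropyl)-3-chloro-4,6-bis(methoxymethoxy)benzoate | COC(=O)c1c(CC(=O)CO[Si](C)(C)C(C)(C)C)c(Cl)c(OCOC)cc1OCOC
F4 | step 13 | 5-chloro-6,8-dihydroxy-3-(hydroxymethyl)-1H-isochromen-1-one | O=c1oc(CO)cc2c(Cl)c(O)cc(O)c12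
F5 | step 17 | [(6,8-bis{[tert-butyl(dimethyl)silyl]oxy}-5-chloro-1-oxo-1H-isochromen-3-yl)methyl]triphenylphosphonium chloride | [Cl-].O=c1oc(C[P+](c2ccccc2)(c2ccccc2)c2ccccc2)cc2c(Cl)c(O[Si](C)(C)C(C)(C)C)cc(O[Si](C)(C)C(C)(C)C)c12
F6 | step 17 | (1Z,3E)-isomer of 25 | C[C@H]1C[C@@H](O[Si](C)(C)C(C)(C)C)[C@H](/C=C/C=C\c2cc3c(Cl)c(O[Si](C)(C)C(C)(C)C)cc(O[Si](C)(C)C(C)(C)C)c3c(=O)o2)O1
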